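The benzoquinone is traced back through a 5-alkyl-3-methoxyphenol to a 5-alkylcyclohexane-1,3-dione, using the mutually meta (1,3,5) placement of ring carbons C2 (OMe), C4 (carbonyl) and C6 (side chain) on the six-membered carbocycle; the C1 oxygen comes last by para oxidation. The key step joins dimethyl malonate and an (E)-alkenyl methyl ketone in one operation: conjugate addition, then Dieckmann-type closure, forming two C–C bonds and the ring. Its precursor is (R,E)-6-silyloxyheptadec-3-en-2-one, whose single stereocentre comes from asymmetric allylboration of dodecanal and is masked as a triisopropylsilyl ether, robust enough for the later hydrolytic decarboxylation.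

Key step: step 4

Remark: the carbinol carbon keeps the descriptor R from 4 to 25, because the order O > CH2 (towards alkene or ring) > CH2 (undecyl) > H never changes; ring stereocentres formed on the way arise as mixtures and vanish on aromatisation.

Step 1
Reactants: 1 dodecanal; 2 (−)-B-allyldiisopinocampheylborane (made from (+)-α-pinene, commercial pentane solution)
Product: 4 (R)-pentadec-1-en-4-ol, via borinate ester 3 (not isolated)
Conditions: 2 (1.3 equiv), Et2O/pentane, −100 → −78 °C; then 3 M NaOH, 30% H2O2, 0 °C → rt
Reagents that add atoms: (−)-B-allyldiisopinocampheylborane (its allyl group), C=CCB([C@H]1[C@H](C)[C@H]2C[C@@H](C1)C2(C)C)[C@H]1[C@H](C)[C@H]2C[C@@H](C1)C2(C)C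
Why: Brown asymmetric allylboration, in which the allyl group is transferred through a closed chair transition state and the isopinocampheyl groups from (+)-α-pinene direct it to the Si face of the aldehyde, should set the R carbinol centre in high enantiomeric purity before oxidative work-up cleaves the borinate.

Step 2
Reactants: 4 (R)-pentadec-1-en-4-ol; 5 triisopropylsilyl trifluoromethanesulfonate
Product: 6 (4R)-4-(triisopropylsilyloxy)pentadec-1-ene
Conditions: TIPSOTf (1.2 equiv), 2,6-lutidine (1.5 equiv), CH2Cl2, 0 °C → rt
Reagents that add atoms: triisopropylsilyl trifluoromethanesulfonate, CC(C)[Si](C(C)C)(C(C)C)OS(=O)(=O)C(F)(F)F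
Why: O-silylation of a secondary alcohol with a silyl triflate and a hindered pyridine base is routine and forms only an O–Si bond, so the stereocentre is untouched.

Step 3
Reactants: 6 (4R)-4-(triisopropylsilyloxy)pentadec-1-ene; 7 methyl vinyl ketone
Product: 8 (R,E)-6-(triisopropylsilyloxy)heptadec-3-en-2-one
Conditions: Hoveyda–Grubbs 2nd-generation catalyst (3 mol%), methyl vinyl ketone (4 equiv), CH2Cl2, 40 °C
Reagents that add atoms: methyl vinyl ketone, CC(=O)C=C
Why: Olefin cross-metathesis between an unhindered terminal alkene and an electron-poor vinyl ketone should give the cross-product selectively as the E enone, the silyl ether being inert to the ruthenium carbene.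

Step 4
Reactants: 8 (R,E)-6-(triisopropylsilyloxy)heptadec-3-en-2-one; 9 dimethyl malonate
Product: 11 methyl 2,4-dioxo-6-[(2R)-2-(triisopropylsilyloxy)tridecyl]cyclohexane-1-carboxylate (mixture of ring epimers), via Michael adduct 10 (not isolated)
Conditions: 9 (1.3 equiv), NaOMe (1.1 equiv), MeOH, 0 °C → rt; then reflux; cold 1 M HCl to pH 4
Reagents that add atoms: dimethyl malonate, COC(=O)CC(=O)OC
Why: Sodium dimethyl malonate adds in a Michael reaction to C4 of the enone, proton transfer then gives the C1 (methyl-side) ketone enolate, which attacks a malonate ester carbonyl and expels methoxide, and the product is held as its stabilised β-dicarbonyl enolate, which drives the equilibria forward. The closest known reaction type is the tandem Michael–Claisen (Dieckmann-type) condensation of malonates with alkenyl methyl ketones, the standard entry to 5-alkylcyclohexane-1,3-diones. The ring closes by a 6-exo-trig acyl substitution, and its regiochemistry is fixed by connectivity because the enolate on the C3 side could only form a four-membered ring. Two ring stereocentres (the former C4 and the malonate carbon) form without control, the latter being epimerisable, and both are erased by decarboxylation and aromatisation, whereas the side-chain R centre is not enolisable and is not touched. The step needs conjugate addition to outrun γ-deprotonation at C5 followed by loss of the silyloxide; this is secured by using the soft malonate anion fully pre-formed and in excess over methoxide, by letting the addition finish at 0 °C to rt before heating, and by the poor leaving-group ability of the silyloxide, and once C4 is saturated no acidic site stands in an eliminating relationship to the oxygen.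

Step 5
Reactants: 11 methyl 2,4-dioxo-6-[(2R)-2-(triisopropylsilyloxy)tridecyl]cyclohexane-1-carboxylate
Product: 13 5-[(2R)-2-(triisopropylsilyloxy)tridecyl]cyclohexane-1,3-dione, via β-keto acid 12 (not isolated)
Conditions: 2 M aq. NaOH (3 equiv), MeOH, 70 °C; then 1 M HCl to pH 3–4, 60 °C
Reagents that add atoms: none
Why: Saponification of the β-keto ester and decarboxylation of the resulting β-keto acid through the usual cyclic transition state on mild acidification is the standard finish of this dione synthesis, and the triisopropylsilyl ether should tolerate both hot aqueous base and brief warming at pH 3–4.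

Step 6
Reactants: 13 5-[(2R)-2-(triisopropylsilyloxy)tridecyl]cyclohexane-1,3-dione; 14 trimethylsilyldiazomethane
Product: 15 3-methoxy-5-[(2R)-2-(triisopropylsilyloxy)tridecyl]cyclohex-2-en-1-one (mixture of C5 epimers)
Conditions: TMSCHN2 (1.5 equiv, 2 M in hexanes), PhMe/MeOH 4:1, 0 °C → rt
Reagents that add atoms: trimethylsilyldiazomethane (its CH carbon becomes the O-methyl carbon), C[Si](C)(C)C=[N+]=[N-]
Why: O-methylation of the acidic enol of a cyclic 1,3-dione by a diazoalkane in methanol is a known, non-acidic esterification-type reaction, and because the dione is symmetric only one constitutional enol ether can form, which differentiates the two ring oxygens.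

Step 7
Reactants: 15 3-methoxy-5-[(2R)-2-(triisopropylsilyloxy)tridecyl]cyclohex-2-en-1-one
Product: 19 3-methoxy-5-[(2R)-2-(triisopropylsilyloxy)tridecyl]phenol, via α′-selenide 16 (not isolated), via selenoxide 17 (not isolated), via dienone 18 (not isolated)
Conditions: LDA (1.2 equiv), THF, −78 °C; PhSeBr (1.2 equiv), −78 °C; then 30% H2O2 (2.5 equiv), pyridine, CH2Cl2, 0 °C → rt
Reagents that add atoms: none
Why: Kinetic deprotonation of the vinylogous ester occurs at the α′ carbon C6, selenenylation should enter anti to the C5 substituent, and selenoxide syn-elimination towards the cis C5–H gives the cross-conjugated dienone that tautomerises irreversibly to the phenol (α-selenenylation/selenoxide elimination), with the methoxy group and the silyl ether inert to base and buffered peroxide.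

Step 8
Reactants: 19 3-methoxy-5-[(2R)-2-(triisopropylsilyloxy)tridecyl]phenol; 20 acetic anhydride
Product: 22 (2R)-1-(3-acetoxy-5-methoxyphenyl)tridecan-2-yl acetate, via diol 21 (not isolated)
Conditions: TBAF (1.5 equiv), THF, rt, Ar; then Et3N, DMAP (cat.), Ac2O (4 equiv), 0 °C → rt
Reagents that add atoms: acetic anhydride, CC(=O)OC(C)=O
Why: Fluoride desilylation followed in the same flask by DMAP-catalysed acetylation of both hydroxyl groups is standard, and since only Si–O and O–acyl bonds change the carbinol configuration is retained.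

Step 9
Reactants: 22 (2R)-1-(3-acetoxy-5-methoxyphenyl)tridecan-2-yl acetate
Product: 23 (2R)-1-(3-hydroxy-5-methoxyphenyl)tridecan-2-yl acetate
Conditions: pyrrolidine (2 equiv), CH2Cl2, 0 °C → rt
Reagents that add atoms: none
Why: Chemoselective aminolysis works because the aryl acetate is an activated ester with a phenoxide leaving group, whereas the hindered secondary alkyl acetate is inert to a secondary amine at room temperature.

Step 10
Reactants: 23 (2R)-1-(3-hydroxy-5-methoxyphenyl)tridecan-2-yl acetate; 24 potassium nitrosodisulfonate (Fremy's salt)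
Product: 25 (2R)-1-(5-methoxy-3,6-dioxocyclohexa-1,4-dien-1-yl)tridecan-2-yl acetate (the target 2-methoxy-6-[(2R)-2-acetoxytridecyl]-1,4-benzoquinone)
Conditions: (KO3S)2NO (2.5 equiv), aq. KH2PO4, acetone/H2O, 0 °C → rt
Reagents that add atoms: potassium nitrosodisulfonate, [K+].[K+].[O]N(S(=O)(=O)[O-])S(=O)(=O)[O-]
Why: In the Teuber oxidation the nitroxyl radical abstracts the phenolic hydrogen, a second equivalent couples at the unsubstituted para carbon between the methoxy- and alkyl-bearing carbons and loss of imidodisulfonate gives the 1,4-quinone, the near-neutral phosphate buffer leaving the secondary acetate intact.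

Compound list
1 | dodecanal | CCCCCCCCCCCC=O | starting material
2 | (−)-B-allyldiisopinocampheylborane | C=CCB([C@H]1[C@H](C)[C@H]2C[C@@H](C1)C2(C)C)[C@H]1[C@H](C)[C@H]2C[C@@H](C1)C2(C)C | starting material
3 | (R)-pentadec-1-en-4-yl diisopinocampheylborinate | CCCCCCCCCCC[C@H](CC=C)OB([C@H]1[C@H](C)[C@H]2C[C@@H](C1)C2(C)C)[C@H]1[C@H](C)[C@H]2C[C@@H](C1)C2(C)C | intermediate (not isolated)
4 | (R)-pentadec-1-en-4-ol | CCCCCCCCCCC[C@H](CC=C)O | intermediate
5 | triisopropylsilyl trifluoromethanesulfonate | CC(C)[Si](C(C)C)(C(C)C)OS(=O)(=O)C(F)(F)F | starting material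
6 | (4R)-4-(triisopropylsilyloxy)pentadec-1-ene | CCCCCCCCCCC[C@H](CC=C)O[Si](C(C)C)(C(C)C)C(C)C | intermediate
7 | methyl vinyl ketone (but-3-en-2-one) | CC(=O)C=C | starting material
8 | (R,E)-6-(triisopropylsilyloxy)heptadec-3-en-2-one | CCCCCCCCCCC[C@H](C/C=C/C(C)=O)O[Si](C(C)C)(C(C)C)C(C)C | intermediate
9 | dimethyl malonate | COC(=O)CC(=O)OC | starting material
10 | dimethyl 2-[(6R)-2-oxo-6-(triisopropylsilyloxy)heptadecan-4-yl]propanedioate (C4 epimers) | CCCCCCCCCCC[C@H](CC(CC(C)=O)C(C(=O)OC)C(=O)OC)O[Si](C(C)C)(C(C)C)C(C)C | intermediate (not isolated)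
11 | methyl 2,4-dioxo-6-[(2R)-2-(triisopropylsilyloxy)tridecyl]cyclohexane-1-carboxylate (ring epimers) | CCCCCCCCCCC[C@H](CC1CC(=O)CC(=O)C1C(=O)OC)O[Si](C(C)C)(C(C)C)C(C)C | intermediate
12 | 2,4-dioxo-6-[(2R)-2-(triisopropylsilyloxy)tridecyl]cyclohexane-1-carboxylic acid | CCCCCCCCCCC[C@H](CC1CC(=O)CC(=O)C1C(=O)O)O[Si](C(C)C)(C(C)C)C(C)C | intermediate (not isolated)
13 | 5-[(2R)-2-(triisopropylsilyloxy)tridecyl]cyclohexane-1,3-dione | CCCCCCCCCCC[C@H](CC1CC(=O)CC(=O)C1)O[Si](C(C)C)(C(C)C)C(C)C | intermediate
14 | trimethylsilyldiazomethane | C[Si](C)(C)C=[N+]=[N-] | starting material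
15 | 3-methoxy-5-[(2R)-2-(triisopropylsilyloxy)tridecyl]cyclohex-2-en-1-one (C5 epimers) | CCCCCCCCCCC[C@H](CC1CC(=O)C=C(OC)C1)O[Si](C(C)C)(C(C)C)C(C)C | intermediate
16 | 3-methoxy-6-(phenylselanyl)-5-[(2R)-2-(triisopropylsilyloxy)tridecyl]cyclohex-2-en-1-one | CCCCCCCCCCC[C@H](CC1CC(OC)=CC(=O)C1[Se]c1ccccc1)O[Si](C(C)C)(C(C)C)C(C)C | intermediate (not isolated)
17 | 6-(benzeneseleninyl)-3-methoxy-5-[(2R)-2-(triisopropylsilyloxy)tridecyl]cyclohex-2-en-1-one | CCCCCCCCCCC[C@H](CC1CC(OC)=CC(=O)C1[Se](=O)c1ccccc1)O[Si](C(C)C)(C(C)C)C(C)C | intermediate (not isolated)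
18 | 3-methoxy-5-[(2R)-2-(triisopropylsilyloxy)tridecyl]cyclohexa-2,5-dien-1-one | CCCCCCCCCCC[C@H](CC1=CC(=O)C=C(OC)C1)O[Si](C(C)C)(C(C)C)C(C)C | intermediate (not isolated)
19 | 3-methoxy-5-[(2R)-2-(triisopropylsilyloxy)tridecyl]phenol | CCCCCCCCCCC[C@H](Cc1cc(O)cc(OC)c1)O[Si](C(C)C)(C(C)C)C(C)C | intermediate
20 | acetic anhydride | CC(=O)OC(C)=O | starting material
21 | 3-[(2R)-2-hydroxytridecyl]-5-methoxyphenol | CCCCCCCCCCC[C@H](Cc1cc(O)cc(OC)c1)O | intermediate (not isolated)
22 | (2R)-1-(3-acetoxy-5-methoxyphenyl)tridecan-2-yl acetate | CCCCCCCCCCC[C@H](Cc1cc(OC(C)=O)cc(OC)c1)OC(C)=O | intermediate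
23 | (2R)-1-(3-hydroxy-5-methoxyphenyl)tridecan-2-yl acetate | CCCCCCCCCCC[C@H](Cc1cc(O)cc(OC)c1)OC(C)=O | intermediate
24 | potassium nitrosodisulfonate (Fremy's salt) | [K+].[K+].[O]N(S(=O)(=O)[O-])S(=O)(=O)[O-] | starting material
25 | (2R)-1-(5-methoxy-3,6-dioxocyclohexa-1,4-dien-1-yl)tridecan-2-yl acetate | CCCCCCCCCCC[C@H](CC1=CC(=O)C=C(OC)C1=O)OC(C)=O | target

Total step count: 10
Longest linear sequence: 10 steps (1 → 25; all other inputs are commercial)

Steps most likely to fail

1. Step 4. Vinylogous deprotonation at C5 of enone 8, followed by expulsion of the silyloxide, may compete with conjugate addition, or the Michael adduct may stall before ring closure. The fallback sets out from 6. Cross-metathesis with methyl acrylate (same ruthenium catalyst) should give methyl (R,E)-5-(triisopropylsilyloxy)hexadec-2-enoate F1, whose γ-hydrogens are far less acidic than those of the enone. Sodium methyl acetoacetate (NaOMe, MeOH, reflux), a less basic nucleophile than malonate, then adds to give dimethyl 2-acetyl-3-[(2R)-2-(triisopropylsilyloxy)tridecyl]pentanedioate F2. In the same flask the acetyl-methyl enolate of F2 closes onto the chain ester, the other classical dihydroresorcinol synthesis, and the route is rejoined at 11.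

2. Step 7. The selenoxide may find no syn hydrogen if selenium enters cis to the side chain, and the electron-rich phenol may be oxidised or selenenylated by selenium(IV)/peroxide as it forms. The fallback sets out from 15. LDA and TMSCl (THF, −78 °C) should give the silyl dienol ether {[(2R)-1-[5-methoxy-3-(trimethylsilyloxy)cyclohexa-2,4-dien-1-yl]tridecan-2-yl]oxy}triisopropylsilane F3. Saegusa–Ito oxidation of F3 with Pd(OAc)2 in MeCN at rt works without peroxide, through a palladium enolate that can reach the C5 hydrogen from either face, and the resulting dienone tautomerises so that the route is rejoined at 19.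

3. Step 10. Radical coupling or attack at an ortho carbon instead of the para carbon may occur, made worse by poor contact between the aqueous oxidant and the lipophilic phenol. The fallback sets out from 23. Two-electron oxidation with PhI(OAc)2 (2.2 equiv) in MeOH at 0 °C, a homogeneous ionic dearomatisation with para trapping by methanol, should give the quinone monoketal (2R)-1-(5,6,6-trimethoxy-3-oxocyclohexa-1,4-dien-1-yl)tridecan-2-yl acetate F4. Mild hydrolysis of F4 (aq. oxalic acid, THF, rt) then rejoins the route at 25.

Further compounds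
F1 | step 4 | methyl (R,E)-5-(triisopropylsilyloxy)hexadec-2-enoate | CCCCCCCCCCC[C@H](C/C=C/C(=O)OC)O[Si](C(C)C)(C(C)C)C(C)C
F2 | step 4 | dimethyl 2-acetyl-3-[(2R)-2-(triisopropylsilyloxy)tridecyl]pentanedioate | CCCCCCCCCCC[C@H](CC(CC(=O)OC)C(C(C)=O)C(=O)OC)O[Si](C(C)C)(C(C)C)C(C)C
F3 | step 7 | {[(2R)-1-[5-methoxy-3-(trimethylsilyloxy)cyclohexa-2,4-dien-1-yl]tridecan-2-yl]oxy}triisopropylsilane | CCCCCCCCCCC[C@H](CC1CC(OC)=CC(O[Si](C)(C)C)=C1)O[Si](C(C)C)(C(C)C)C(C)C
F4 | step 10 | (2R)-1-(5,6,6-trimethoxy-3-oxocyclohexa-1,4-dien-1-yl)tridecan-2-yl acetate | CCCCCCCCCCC[C@H](CC1=CC(=O)C=C(OC)C1(OC)OC)OC(C)=O
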